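**Retrosynthetic overview** (target numbering: ring C1 (C=O), C2, C3 (C–OH), C4, C5 (CHOH), C6; side chain C1' (C=O) to C9')

1. Feature: ring carbon C3 (drawn as the enol C–OH) and side-chain carbonyl C1' are carbonyl-level carbons held 1,3 through ring carbon C2. Bridged by N–O (C3=N–O–C1'=C2) they are an isoxazole fused to the six-membered ring, so 19 is unmasked from isoxazolone 15.
2. 15 comes from nitrile oxide 14 (aldoxime 13) by an intramolecular nitrile oxide–ynone cycloaddition that makes C2–C3 and O–C1' and closes the carbocycle and the isoxazole together; this is the only ring-forming step.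
3. 13 comes from hydroxy Weinreb amide 9 and the lithium acetylide of alkyne 5 (C1–C2 bond), then alcohol oxidation and oximation of the aldehyde.
4. 9 comes from 3-silyloxyglutaric anhydride 6: desymmetrising methanolysis sets C5, borane reduces the acid arm, and the ester arm becomes the N-methoxy-N-methylamide.
5. 5 comes from aryl bromide 1 and 1,8-dibromooctane 2 (copper-catalysed aryl Grignard coupling), then displacement by lithium acetylide.

Key step: step 9

Remark on the descriptor: in the free 2-acyl-1,3-dione the proton shift between O–C1 and O–C3 exchanges the two ring arms of C5, so the (S) label of 19 belongs to the drawn tautomer only. C5 is a true stereocentre up to 16, and 17–19 are drawn with the former C=N carbon as C3–OH, which is the tautomer of the given SMILES.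

Remark on step 3: the quinidine-derived catalyst is assumed to deliver the (S)-half-ester 7. The sense is to be checked on the first run against the known (R)-enantiomer; if it is opposite, the pseudo-enantiomeric (DHQ)2AQN is used with nothing else changed.

**Route**

Step 1
Reactants: 1 1,2-bis(benzyloxy)-4-bromobenzene; 2 1,8-dibromooctane
Product: 4 1,2-bis(benzyloxy)-4-(8-bromooctyl)benzene, via aryl Grignard reagent 3 (not isolated)
Conditions: Mg, cat. I2, THF, reflux; then added to 2 (4 equiv), Li2CuCl4 (3 mol%), THF, −10 °C → rt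
Reagents that add atoms: none
Why: Copper-catalysed Kumada-type coupling of an aryl Grignard reagent with a primary alkyl bromide should give the ω-bromoalkylarene, the excess of 2 keeping double arylation low and the benzyl ethers being inert to the Grignard reagent.

Step 2
Reactants: 4 1,2-bis(benzyloxy)-4-(8-bromooctyl)benzene
Product: 5 1,2-bis(benzyloxy)-4-(dec-9-yn-1-yl)benzene
Conditions: LiC≡CH·H2NCH2CH2NH2 (2 equiv), DMSO, 10 °C → rt
Reagents that add atoms: lithium acetylide ethylenediamine complex, [Li]C#C.NCCN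
Why: SN2 alkylation of lithium acetylide by a primary bromide in DMSO is a standard route to terminal alkynes and leaves aryl benzyl ethers untouched.

Step 3
Reactants: 6 3-[(tert-butyldimethylsilyl)oxy]glutaric anhydride
Product: 7 (3S)-3-[(tert-butyldimethylsilyl)oxy]-5-methoxy-5-oxopentanoic acid
Conditions: MeOH (10 equiv), (DHQD)2AQN (20 mol%), Et2O, −40 °C
Reagents that add atoms: methanol, CO
Why: Cinchona-alkaloid-catalysed desymmetrising alcoholysis of a meso anhydride, in which the quinuclidine nitrogen delivers methanol by general-base catalysis to one of the two enantiotopic carbonyl groups, sets C3 of 7 (C5 of the target) under catalyst control.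

Step 4
Reactants: 7 (3S)-3-[(tert-butyldimethylsilyl)oxy]-5-methoxy-5-oxopentanoic acid
Product: 8 methyl (3S)-3-[(tert-butyldimethylsilyl)oxy]-5-hydroxypentanoate
Conditions: BH3·SMe2 (1.3 equiv), THF, 0 °C → rt; MeOH quench, aqueous work-up
Reagents that add atoms: none
Why: Chemoselective borane reduction of a carboxylic acid in the presence of a methyl ester (through the acyloxyborane) should give the hydroxy ester with the silyl ether and the stereocentre unaffected.

Step 5
Reactants: 8 methyl (3S)-3-[(tert-butyldimethylsilyl)oxy]-5-hydroxypentanoate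
Product: 9 (3S)-3-[(tert-butyldimethylsilyl)oxy]-5-hydroxy-N-methoxy-N-methylpentanamide
Conditions: MeNHOMe·HCl (4 equiv), AlMe3 (4 equiv), CH2Cl2, 0 °C → rt; aq. Rochelle salt
Reagents that add atoms: N,O-dimethylhydroxylamine hydrochloride, CNOC.Cl
Why: Weinreb aminolysis of the ester with the aluminium amide is Lewis-acidic and not basic, so the β-silyloxy group should not eliminate, and any δ-lactone formed from 8 is opened to the same amide.

Step 6
Reactants: 9 (3S)-3-[(tert-butyldimethylsilyl)oxy]-5-hydroxy-N-methoxy-N-methylpentanamide; 5 1,2-bis(benzyloxy)-4-(dec-9-yn-1-yl)benzene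
Product: 11 (3S)-15-[3,4-bis(benzyloxy)phenyl]-3-[(tert-butyldimethylsilyl)oxy]-1-hydroxypentadec-6-yn-5-one, via lithium acetylide 10 (not isolated)
Conditions: 5 (2.4 equiv), n-BuLi (2.3 equiv), THF, −78 °C; then 9, −78 → −30 °C; AcOH quench at −78 °C
Reagents that add atoms: none
Why: Weinreb ketone synthesis, in which the alkynyllithium adds once to the N-methoxy-N-methylamide to give a chelated tetrahedral intermediate that collapses to the ynone only on the cold acidic quench (which also stops conjugate addition of the released amine), the first equivalent of acetylide serving as base for the free hydroxyl.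

Step 7
Reactants: 11 (3S)-15-[3,4-bis(benzyloxy)phenyl]-3-[(tert-butyldimethylsilyl)oxy]-1-hydroxypentadec-6-yn-5-one
Product: 12 (3S)-15-[3,4-bis(benzyloxy)phenyl]-3-[(tert-butyldimethylsilyl)oxy]-5-oxopentadec-6-ynal
Conditions: Dess–Martin periodinane (1.3 equiv), CH2Cl2, 0 °C → rt
Reagents that add atoms: none
Why: Dess–Martin oxidation of the primary alcohol proceeds without base, which avoids β-elimination of the silyloxy group flanked by two carbonyl groups; any six-membered hemiketal form of 11 is in equilibrium with the open hydroxy ketone that is oxidised.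

Step 8
Reactants: 12 (3S)-15-[3,4-bis(benzyloxy)phenyl]-3-[(tert-butyldimethylsilyl)oxy]-5-oxopentadec-6-ynal
Product: 13 (3S)-15-[3,4-bis(benzyloxy)phenyl]-3-[(tert-butyldimethylsilyl)oxy]-5-oxopentadec-6-ynal oxime (E/Z mixture)
Conditions: NH2OH·HCl (1.05 equiv), NaOAc (1.1 equiv), EtOH/THF, 0 °C, short reaction time
Reagents that add atoms: hydroxylamine hydrochloride, NO.Cl
Why: Oxime condensation should be chemoselective because an unhindered aliphatic aldehyde condenses with hydroxylamine in acetate buffer at 0 °C far faster than the conjugated ynone undergoes carbonyl or conjugate addition, and only a slight excess of reagent is present.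

Step 9
Reactants: 13 (3S)-15-[3,4-bis(benzyloxy)phenyl]-3-[(tert-butyldimethylsilyl)oxy]-5-oxopentadec-6-ynal oxime
Product: 15 (6S)-3-{8-[3,4-bis(benzyloxy)phenyl]octyl}-6-[(tert-butyldimethylsilyl)oxy]-6,7-dihydro-2,1-benzisoxazol-4(5H)-one, via nitrile oxide 14 (not isolated)
Conditions: 13 added over 8 h to PhI(OAc)2 (1.2 equiv), TFA (10 mol%), MeOH/CH2Cl2, 0 °C → rt; final concentration about 0.005 M
Reagents that add atoms: none
Why: PhI(OAc)2 (trivalent iodine) dehydrogenates the aldoxime to nitrile oxide 14 without base, and the dipole then adds across the ynone triple bond in a concerted [3+2] cycloaddition in which its carbon (ring C3) bonds to the proximal alkyne carbon C2 and its oxygen to C1'; the closest known reaction type is the intramolecular nitrile oxide–alkyne cycloaddition to ring-fused isoxazoles. The carbocycle closes as a six-membered ring through the new C2–C3 bond, the four-atom tether C4–C5–C6–C1 spanning the two reacting carbons, and the isoxazole closes in the same event as the fused five-membered ring C3=N–O–C1'=C2. No stereocentre is formed; C5 (C6 of 15) is carried unchanged from 7 and remains stereogenic because C1 is a ketone and C3 an isoxazole C=N. Regiochemistry is fixed by the tether, since the reverse orientation would require a 3,5-bridged isoxazole with a four-atom bridge, and it is matched electronically because the dipole oxygen goes to the β-carbon of the ynone. The step needs cyclisation to outrun dimerisation of the dipole and loss of the β-silyloxy group, which slow addition at high dilution and the absence of base should secure.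

Step 10
Reactants: 15 (6S)-3-{8-[3,4-bis(benzyloxy)phenyl]octyl}-6-[(tert-butyldimethylsilyl)oxy]-6,7-dihydro-2,1-benzisoxazol-4(5H)-one
Product: 16 (5S)-3-amino-2-{9-[3,4-bis(benzyloxy)phenyl]nonanoyl}-5-[(tert-butyldimethylsilyl)oxy]cyclohex-2-en-1-one
Conditions: H2 (1 atm), Raney Ni (washed to neutrality), EtOH/THF, rt
Reagents that add atoms: none
Why: Catalytic hydrogenolysis of the weak isoxazole N–O bond gives the vinylogous amide (β-enaminone), a standard unmasking that should spare the aryl benzyl ethers and the silyl ether at 1 atm and room temperature.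

Step 11
Reactants: 16 (5S)-3-amino-2-{9-[3,4-bis(benzyloxy)phenyl]nonanoyl}-5-[(tert-butyldimethylsilyl)oxy]cyclohex-2-en-1-one
Product: 17 (5S)-2-{9-[3,4-bis(benzyloxy)phenyl]nonanoyl}-5-[(tert-butyldimethylsilyl)oxy]-3-hydroxycyclohex-2-en-1-one
Conditions: aq. NaOH (1 M), EtOH/THF, 40 °C, argon; then aq. HCl to pH 3 at 0 °C
Reagents that add atoms: water, O
Why: Addition–elimination hydrolysis of the push–pull enaminodiketone by hydroxide at C3 is driven by formation of the delocalised triketone enolate, which is itself resistant to β-elimination, and the benzyl and silyl ethers are stable to aqueous base.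

Step 12
Reactants: 17 (5S)-2-{9-[3,4-bis(benzyloxy)phenyl]nonanoyl}-5-[(tert-butyldimethylsilyl)oxy]-3-hydroxycyclohex-2-en-1-one
Product: 18 (5S)-2-{9-[3,4-bis(benzyloxy)phenyl]nonanoyl}-3,5-dihydroxycyclohex-2-en-1-one
Conditions: HF·pyridine, pyridine, THF, 0 °C → rt
Reagents that add atoms: none
Why: Fluoride-mediated desilylation with pyridine-buffered HF·pyridine is mild enough to avoid acid- or base-induced dehydration of the β-hydroxy dione to the resorcinol.

Step 13
Reactants: 18 (5S)-2-{9-[3,4-bis(benzyloxy)phenyl]nonanoyl}-3,5-dihydroxycyclohex-2-en-1-one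
Product: 19 (5S)-2-[9-(3,4-dihydroxyphenyl)nonanoyl]-3,5-dihydroxycyclohex-2-en-1-one
Conditions: H2 (1 atm), 10% Pd/C, EtOAc/MeOH, rt; filtration under argon
Reagents that add atoms: none
Why: Hydrogenolysis of the aryl benzyl ethers over Pd/C under neutral conditions frees the catechol in the last step, so the air-sensitive product needs only filtration and evaporation.

**Compound list**

1 | 1,2-bis(benzyloxy)-4-bromobenzene | Brc1ccc(OCc2ccccc2)c(OCc3ccccc3)c1 | starting material
2 | 1,8-dibromooctane | BrCCCCCCCCBr | starting material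
3 | [3,4-bis(benzyloxy)phenyl]magnesium bromide | Br[Mg]c1ccc(OCc2ccccc2)c(OCc3ccccc3)c1 | intermediate
4 | 1,2-bis(benzyloxy)-4-(8-bromooctyl)benzene | BrCCCCCCCCc1ccc(OCc2ccccc2)c(OCc3ccccc3)c1 | intermediate
5 | 1,2-bis(benzyloxy)-4-(dec-9-yn-1-yl)benzene | C#CCCCCCCCCc1ccc(OCc2ccccc2)c(OCc3ccccc3)c1 | intermediate
6 | 3-[(tert-butyldimethylsilyl)oxy]glutaric anhydride | O=C1CC(O[Si](C)(C)C(C)(C)C)CC(=O)O1 | starting material
7 | (3S)-3-[(tert-butyldimethylsilyl)oxy]-5-methoxy-5-oxopentanoic acid | OC(=O)C[C@H](O[Si](C)(C)C(C)(C)C)CC(=O)OC | intermediate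
8 | methyl (3S)-3-[(tert-butyldimethylsilyl)oxy]-5-hydroxypentanoate | OCC[C@H](O[Si](C)(C)C(C)(C)C)CC(=O)OC | intermediate
9 | (3S)-3-[(tert-butyldimethylsilyl)oxy]-5-hydroxy-N-methoxy-N-methylpentanamide | OCC[C@H](O[Si](C)(C)C(C)(C)C)CC(=O)N(C)OC | intermediate
10 | {10-[3,4-bis(benzyloxy)phenyl]dec-1-yn-1-yl}lithium | [Li]C#CCCCCCCCCc1ccc(OCc2ccccc2)c(OCc3ccccc3)c1 | intermediate
11 | (3S)-15-[3,4-bis(benzyloxy)phenyl]-3-[(tert-butyldimethylsilyl)oxy]-1-hydroxypentadec-6-yn-5-one | OCC[C@H](O[Si](C)(C)C(C)(C)C)CC(=O)C#CCCCCCCCCc1ccc(OCc2ccccc2)c(OCc3ccccc3)c1 | intermediate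
12 | (3S)-15-[3,4-bis(benzyloxy)phenyl]-3-[(tert-butyldimethylsilyl)oxy]-5-oxopentadec-6-ynal | O=CC[C@H](O[Si](C)(C)C(C)(C)C)CC(=O)C#CCCCCCCCCc1ccc(OCc2ccccc2)c(OCc3ccccc3)c1 | intermediate
13 | (3S)-15-[3,4-bis(benzyloxy)phenyl]-3-[(tert-butyldimethylsilyl)oxy]-5-oxopentadec-6-ynal oxime (E/Z mixture) | ON=CC[C@H](O[Si](C)(C)C(C)(C)C)CC(=O)C#CCCCCCCCCc1ccc(OCc2ccccc2)c(OCc3ccccc3)c1 | intermediate
14 | (3S)-15-[3,4-bis(benzyloxy)phenyl]-3-[(tert-butyldimethylsilyl)oxy]-5-oxopentadec-6-ynenitrile oxide | [O-][N+]#CC[C@H](O[Si](C)(C)C(C)(C)C)CC(=O)C#CCCCCCCCCc1ccc(OCc2ccccc2)c(OCc3ccccc3)c1 | intermediate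
15 | (6S)-3-{8-[3,4-bis(benzyloxy)phenyl]octyl}-6-[(tert-butyldimethylsilyl)oxy]-6,7-dihydro-2,1-benzisoxazol-4(5H)-one | O=C1C[C@@H](O[Si](C)(C)C(C)(C)C)Cc2noc(CCCCCCCCc3ccc(OCc4ccccc4)c(OCc5ccccc5)c3)c21 | intermediate
16 | (5S)-3-amino-2-{9-[3,4-bis(benzyloxy)phenyl]nonanoyl}-5-[(tert-butyldimethylsilyl)oxy]cyclohex-2-en-1-one | O=C1C[C@@H](O[Si](C)(C)C(C)(C)C)CC(N)=C1C(=O)CCCCCCCCc2ccc(OCc3ccccc3)c(OCc4ccccc4)c2 | intermediate
17 | (5S)-2-{9-[3,4-bis(benzyloxy)phenyl]nonanoyl}-5-[(tert-butyldimethylsilyl)oxy]-3-hydroxycyclohex-2-en-1-one | O=C(CCCCCCCCc1ccc(OCc2ccccc2)c(OCc3ccccc3)c1)C1=C(O)C[C@H](O[Si](C)(C)C(C)(C)C)CC1=O | intermediate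
18 | (5S)-2-{9-[3,4-bis(benzyloxy)phenyl]nonanoyl}-3,5-dihydroxycyclohex-2-en-1-one | O=C(CCCCCCCCc1ccc(OCc2ccccc2)c(OCc3ccccc3)c1)C1=C(O)C[C@H](O)CC1=O | intermediate
19 | (5S)-2-[9-(3,4-dihydroxyphenyl)nonanoyl]-3,5-dihydroxycyclohex-2-en-1-one (CNP0178179.1) | O=C(CCCCCCCCc1ccc(O)c(O)c1)C1=C(O)C[C@H](O)CC1=O | target

**Step count**

Total: 13 steps. Longest linear sequence: 11 steps (steps 3 to 13, from anhydride 6).

**Steps most likely to fail**

Step 9. Cyclisation may be too slow relative to dimerisation of the dipole, or the ketone-activated methylene may lose the silyloxy group by elimination followed by aromatisation. The fallback sets out from 13 and comes back at 15; it removes the ketone activation during ring closure.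
- Luche reduction of the ynone carbonyl (NaBH4, CeCl3·7H2O, MeOH, −40 °C), which leaves the oxime intact, should give the propargylic alcohol (3S)-15-[3,4-bis(benzyloxy)phenyl]-3-[(tert-butyldimethylsilyl)oxy]-5-hydroxypentadec-6-ynal oxime F1 as a mixture of C5 epimers.
- Oxidation of the oxime with PhI(OAc)2 under the same dilution, with cycloaddition onto the now unconjugated and more flexible alkynol, should give the carbinol (6S)-3-{8-[3,4-bis(benzyloxy)phenyl]octyl}-6-[(tert-butyldimethylsilyl)oxy]-4,5,6,7-tetrahydro-2,1-benzisoxazol-4-ol F2.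
- Dess–Martin oxidation of the carbinol, which also removes the epimeric centre, returns 15.

Step 11. Hydroxide may act as a base on the enaminone (deprotonation next to the ring ketone, loss of the silyloxy group and aromatisation), or fail to add to the N–H-deprotonated enaminone so that hydrolysis stalls. The fallback sets out from 16 and comes back at 17; it turns nitrogen into a better leaving group.
- Treatment of 16 with Boc2O and DMAP in MeCN at rt should give the carbamate tert-butyl N-[(5S)-2-{9-[3,4-bis(benzyloxy)phenyl]nonanoyl}-5-[(tert-butyldimethylsilyl)oxy]-3-oxocyclohex-1-en-1-yl]carbamate F3.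
- LiOH in aqueous THF at 0 °C should then displace tert-butyl carbamate from C3 (the known activation of amides as N-Boc derivatives for mild hydrolysis, applied to the vinylogous amide) and give 17 after acidification.

Step 8. Carbonyl or conjugate addition of hydroxylamine to the ynone may compete with condensation at the aldehyde. The fallback sets out from 9 and comes back at 13, bypassing 11 and 12, so that hydroxylamine never meets the ynone.
- Dess–Martin oxidation of 9 should give the aldehyde (3S)-3-[(tert-butyldimethylsilyl)oxy]-N-methoxy-N-methyl-5-oxopentanamide F4.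
- Condensation with NH2OH·HCl/NaOAc, with no competing electrophile present, should give the oxime (3S)-3-[(tert-butyldimethylsilyl)oxy]-5-(hydroxyimino)-N-methoxy-N-methylpentanamide F5.
- Addition of lithium acetylide 10 (2.4 equiv, the first equivalent deprotonating the oxime O–H) at −78 °C with a cold AcOH quench should give 13 directly.

**Further compounds**

F1 | step 9 | (3S)-15-[3,4-bis(benzyloxy)phenyl]-3-[(tert-butyldimethylsilyl)oxy]-5-hydroxypentadec-6-ynal oxime (C5 epimers, E/Z mixture) | ON=CC[C@H](O[Si](C)(C)C(C)(C)C)CC(O)C#CCCCCCCCCc1ccc(OCc2ccccc2)c(OCc3ccccc3)c1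
F2 | step 9 | (6S)-3-{8-[3,4-bis(benzyloxy)phenyl]octyl}-6-[(tert-butyldimethylsilyl)oxy]-4,5,6,7-tetrahydro-2,1-benzisoxazol-4-ol (C4 epimers) | OC1C[C@@H](O[Si](C)(C)C(C)(C)C)Cc2noc(CCCCCCCCc3ccc(OCc4ccccc4)c(OCc5ccccc5)c3)c21
F3 | step 11 | tert-butyl N-[(5S)-2-{9-[3,4-bis(benzyloxy)phenyl]nonanoyl}-5-[(tert-butyldimethylsilyl)oxy]-3-oxocyclohex-1-en-1-yl]carbamate | O=C1C[C@@H](O[Si](C)(C)C(C)(C)C)CC(NC(=O)OC(C)(C)C)=C1C(=O)CCCCCCCCc2ccc(OCc3ccccc3)c(OCc4ccccc4)c2
F4 | step 8 | (3S)-3-[(tert-butyldimethylsilyl)oxy]-N-methoxy-N-methyl-5-oxopentanamide | O=CC[C@H](O[Si](C)(C)C(C)(C)C)CC(=O)N(C)OC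
F5 | step 8 | (3S)-3-[(tert-butyldimethylsilyl)oxy]-5-(hydroxyimino)-N-methoxy-N-methylpentanamide (E/Z mixture) | ON=CC[C@H](O[Si](C)(C)C(C)(C)C)CC(=O)N(C)OC
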